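**Plan**

Locants: ring A = C1, C2, C3, C4 (bearing the exocyclic CH2, C11), C5, C10; ring B = C5 to C10; Ar = 2,3,5,6-tetramethoxyphenyl, ArCH2 sits on C9; β = the face of ring B that carries the C8 and C9 methyl groups.
Retrosynthesis: the hydroxy(methoxy)quinone goes back to the tetramethoxyarene and a helper carbonyl is placed on C6; the C4–C5 bond of ring A is then cut, because the C4=C11 methylene bonded to the quaternary ring-fusion carbon C5 (β,γ to C6) is the retron of an enol–alkyne (Conia-ene type) carbocyclisation of a C5=C6 silyl enol ether onto a C4≡C11 alkyne.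
Further cuts: C10–C1 (pentynyl tether, by 1,2-addition and oxidative 1,3-transposition), C5–CH3, C9–CH2Ar (enolate benzylation) and C8–CH3 (conjugate addition) of a ring B bought as 2-methylcyclohex-2-enone.
Forward order: ring B is decorated at C8, C9, C5 and C10, the arene is attached in step 4, ring A is closed last in step 11, then C6 is deoxygenated and the arene oxidised to the quinone.
Stereochemistry: C8 from a ligand-controlled copper-catalysed methyl addition; C9 from alkylation anti to the C8 methyl; C10 from axial protonation in a dissolving-metal reduction; C5 from the C10 tether in the key step (cis ring fusion).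

Key step: step 11

**Route**

Step 1
Reactants: 1 1,2,4,5-tetramethoxybenzene
Product: 3 (2,3,5,6-tetramethoxyphenyl)methanol, via aryllithium 2 (not isolated)
Conditions: n-BuLi, TMEDA, THF, 0 °C; (CH2O)n, 0 °C to rt; aq. NH4Cl
Reagents that add atoms: paraformaldehyde (formaldehyde), C=O
Why: Directed ortho-lithiation at the position flanked by two methoxy groups, then hydroxymethylation of the aryllithium with formaldehyde; no stereocentre is formed.

Step 2
Reactants: 3 (2,3,5,6-tetramethoxyphenyl)methanol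
Product: 4 3-(bromomethyl)-1,2,4,5-tetramethoxybenzene
Conditions: PBr3, CH2Cl2, 0 °C
Reagents that add atoms: phosphorus tribromide, BrP(Br)Br
Why: Standard conversion of an electron-rich benzylic alcohol into the bromide through its phosphite ester; the bromide should be used directly.

Step 3
Reactants: 5 2-methylcyclohex-2-en-1-one
Product: 7 trimethyl{[(3S)-2,3-dimethylcyclohex-1-en-1-yl]oxy}silane, via magnesium enolate 6 (not isolated)
Conditions: MeMgBr, CuBr·SMe2 (5 mol %), chiral TADDOL-derived phosphine–phosphite ligand (6 mol %), 2-methyltetrahydrofuran, –78 °C; then Me3SiCl, Et3N, –78 °C to rt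
Reagents that add atoms: methylmagnesium bromide, C[Mg]Br; chlorotrimethylsilane, C[Si](C)(C)Cl
Why: Copper-catalysed enantioselective conjugate addition of a Grignard reagent to a cyclic enone with O-silylation of the enolate; the chiral ligand on copper selects the enone face, and the ligand enantiomer is chosen so that C8 is formed with the (S) configuration.

Step 4
Reactants: 7 trimethyl{[(3S)-2,3-dimethylcyclohex-1-en-1-yl]oxy}silane; 4 3-(bromomethyl)-1,2,4,5-tetramethoxybenzene
Product: 9 (2R,3S)-2-(ArCH2)-2,3-dimethylcyclohexan-1-one, via lithium enolate 8 (not isolated)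
Conditions: MeLi, THF, 0 °C to rt; then 4, –78 °C to 0 °C
Reagents that add atoms: none
Why: Alkylation of the regiodefined lithium enolate released from the silyl enol ether; allylic 1,2-strain holds the C8 methyl pseudoaxial, so the benzylic bromide should enter anti to it and give quaternary C9 with ArCH2 trans to the C8 methyl.

Step 5
Reactants: 9 (2R,3S)-2-(ArCH2)-2,3-dimethylcyclohexan-1-one
Product: 11 (2R,3S)-2-(ArCH2)-2,3,6-trimethylcyclohexan-1-one (both C6 epimers), via lithium enolate 10 (not isolated)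
Conditions: LiN(i-Pr)2, THF, –78 °C; MeI, –78 °C to rt
Reagents that add atoms: iodomethane, CI
Why: Enolate methylation; C9 is quaternary, so only C5 can be enolised, and the new C5 centre is erased in step 6.

Step 6
Reactants: 11 (2R,3S)-2-(ArCH2)-2,3,6-trimethylcyclohexan-1-one
Product: 13 (5S,6R)-6-(ArCH2)-2,5,6-trimethylcyclohex-2-en-1-one, via silyl enol ether 12 (not isolated)
Conditions: Me3SiOTf, Et3N, CH2Cl2, 0 °C to rt; then Pd(OAc)2, MeCN, rt
Reagents that add atoms: none
Why: Saegusa–Ito oxidation; the only possible silyl enol ether is palladated at C5 and β-hydride elimination toward C6 should give the endocyclic 2-methyl enone, with no stereocentre formed.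

Step 7
Reactants: 13 (5S,6R)-6-(ArCH2)-2,5,6-trimethylcyclohex-2-en-1-one; 14 (5-chloropent-1-yn-1-yl)trimethylsilane
Product: 16 (5S,6R)-6-(ArCH2)-2,5,6-trimethyl-1-[5-(trimethylsilyl)pent-4-yn-1-yl]cyclohex-2-en-1-ol (both C1 epimers), via Grignard reagent 15 (not isolated)
Conditions: 14, Mg, THF, reflux; CeCl3, THF, –78 °C; then 13, –78 °C to 0 °C; aq. NH4Cl
Reagents that add atoms: none
Why: Organocerium-mediated 1,2-addition of a primary Grignard reagent to a hindered enone, which suppresses enolisation and 1,4-addition; the carbinol configuration is irrelevant because it is lost in step 8.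

Step 8
Reactants: 16 (5S,6R)-6-(ArCH2)-2,5,6-trimethyl-1-[5-(trimethylsilyl)pent-4-yn-1-yl]cyclohex-2-en-1-ol
Product: 17 (4R,5S)-4-(ArCH2)-2,4,5-trimethyl-3-[5-(trimethylsilyl)pent-4-yn-1-yl]cyclohex-2-en-1-one
Conditions: pyridinium chlorochromate (C5H5NH)(CrO3Cl), 4 Å molecular sieves, CH2Cl2, rt
Reagents that add atoms: pyridinium chlorochromate, [O-][Cr](=O)(=O)Cl.c1cc[nH+]cc1
Why: Babler–Dauben oxidative transposition; the tertiary allylic chromate ester shifts [3,3] to C6 and is oxidised, which places the helper carbonyl on C6 and the tether on C10 without forming a stereocentre.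

Step 9
Reactants: 17 (4R,5S)-4-(ArCH2)-2,4,5-trimethyl-3-[5-(trimethylsilyl)pent-4-yn-1-yl]cyclohex-2-en-1-one
Product: 19 {[(3S,4R,5S)-4-(ArCH2)-2,4,5-trimethyl-3-[5-(trimethylsilyl)pent-4-yn-1-yl]cyclohex-1-en-1-yl]oxy}tri(propan-2-yl)silane, via lithium enolate 18 (not isolated)
Conditions: Li (2.2 equiv), NH3(l)/THF, t-BuOH (1 equiv), –78 °C; isoprene; NH3 removed; i-Pr3SiOTf (2.2 equiv), Et3N, THF, –78 °C to 0 °C
Reagents that add atoms: triisopropylsilyl trifluoromethanesulfonate, CC(C)[Si](OS(=O)(=O)C(F)(F)F)(C(C)C)C(C)C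
Why: Dissolving-metal reduction of the enone gives the C5=C6 lithium enolate regiospecifically, which is trapped on oxygen; C10 should be protonated axially on the α face, because the other axial approach is blocked by the C8 methyl in the alternative half-chair, so that H-10 is α and the tether, ArCH2 and C8 methyl are all equatorial.

Step 10
Reactants: 19 {[(3S,4R,5S)-4-(ArCH2)-2,4,5-trimethyl-3-[5-(trimethylsilyl)pent-4-yn-1-yl]cyclohex-1-en-1-yl]oxy}tri(propan-2-yl)silane
Product: 20 {[(3S,4R,5S)-4-(ArCH2)-2,4,5-trimethyl-3-(pent-4-yn-1-yl)cyclohex-1-en-1-yl]oxy}tri(propan-2-yl)silane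
Conditions: K2CO3, MeOH/THF, rt
Reagents that add atoms: none
Why: Base-catalysed methanolysis of the alkynyl C–Si bond, which is far more labile than the hindered triisopropylsilyl enol ether; no stereocentre is touched.

Step 11
Reactants: 20 {[(3S,4R,5S)-4-(ArCH2)-2,4,5-trimethyl-3-(pent-4-yn-1-yl)cyclohex-1-en-1-yl]oxy}tri(propan-2-yl)silane
Product: 21 (3S,4R,4aS,8aR)-4-(ArCH2)-3,4,8a-trimethyl-8-methylideneoctahydronaphthalen-1(2H)-one (cis-fused)
Conditions: Ph3PAuCl (5 mol %), AgBF4 (5 mol %), CH2Cl2/MeOH (10:1), rt to 40 °C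
Reagents that add atoms: none
Why: Cationic monovalent gold binds the terminal alkyne C4≡C11 and the silyl enol ether carbon C5 attacks the internal carbon C4 anti to gold, after which methanol takes the silyl group from oxygen and protonates the vinyl–gold bond at C11, releasing the C6 ketone with the C4=CH2 group. The closest known reaction type is the gold-catalysed carbocyclisation of silyl enol ethers onto alkynes, the mild variant of the Conia-ene reaction. Ring A closes in the 6-exo-dig mode, the Markovnikov bias of the gold–alkyne complex favouring attack at the substituted alkyne carbon over the 7-endo path. The only new stereocentre, quaternary C5, is controlled by C10: the three-carbon tether can deliver the alkyne only to the face of the planar enol ether on which it stands, so C4 should add on the β face and the C5 methyl end up cis to H-10. The step needs cis ring-fusion selectivity and C-attack at C5 only; the first is secured by the short tether together with allylic 1,2-strain between the C5 methyl and C1 (which tilts the tether pseudoaxial on the β face while the then pseudoaxial ArCH2 group screens the α face), the second by the enol ether having been fixed at C5=C6 in step 9.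

Step 12
Reactants: 21 (3S,4R,4aS,8aR)-4-(ArCH2)-3,4,8a-trimethyl-8-methylideneoctahydronaphthalen-1(2H)-one
Product: 23 1,2,4,5-tetramethoxy-3-{[(1R,2S,4aR,8aS)-1,2,4a-trimethyl-5-methylidenedecahydronaphthalen-1-yl]methyl}benzene, via hydrazone 22 (not isolated)
Conditions: N2H4·H2O, KOH, diethylene glycol, 130 °C then 200 °C
Reagents that add atoms: none
Why: Wolff–Kishner reduction (Huang-Minlon modification) removes the helper carbonyl at C6; C5 is quaternary, so the β,γ double bond cannot move into conjugation and no stereocentre is touched.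

Step 13
Reactants: 23 1,2,4,5-tetramethoxy-3-{[(1R,2S,4aR,8aS)-1,2,4a-trimethyl-5-methylidenedecahydronaphthalen-1-yl]methyl}benzene
Product: 24 2,5-dimethoxy-3-{[(1R,2S,4aR,8aS)-1,2,4a-trimethyl-5-methylidenedecahydronaphthalen-1-yl]methyl}cyclohexa-2,5-diene-1,4-dione
Conditions: (NH4)2Ce(NO3)6, MeCN/H2O, 0 °C
Reagents that add atoms: water, O
Why: Oxidative demethylation of a para-dimethoxyarene to the para-quinone by tetravalent cerium; both para pairs of the symmetric arene lead to the same 3-alkyl-2,5-dimethoxyquinone and the isolated alkene should be untouched.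

Step 14
Reactants: 24 2,5-dimethoxy-3-{[(1R,2S,4aR,8aS)-1,2,4a-trimethyl-5-methylidenedecahydronaphthalen-1-yl]methyl}cyclohexa-2,5-diene-1,4-dione
Product: 26 2-hydroxy-5-methoxy-3-{[(1R,2S,4aR,8aS)-1,2,4a-trimethyl-5-methylidenedecahydronaphthalen-1-yl]methyl}cyclohexa-2,5-diene-1,4-dione (CID21727418), via potassium salt 25 (not isolated)
Conditions: KOH, MeOH/H2O, rt; then 1 M HCl
Reagents that add atoms: potassium hydroxide, [K+].[OH-]
Why: Addition–elimination (vinylogous ester saponification) at the methoxy group next to the alkyl substituent, which is twisted out of conjugation and therefore the more electrophilic, the resulting hydroxyquinone anion resisting a second substitution; selective monohydrolysis of 3-alkyl-2,5-dimethoxybenzoquinones is a known reaction type.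

**Compound list**

1 | 1,2,4,5-tetramethoxybenzene | COc1cc(OC)c(OC)cc1OC | starting material
2 | (2,3,5,6-tetramethoxyphenyl)lithium | [Li]c1c(OC)c(OC)cc(OC)c1OC | intermediate
3 | (2,3,5,6-tetramethoxyphenyl)methanol | OCc1c(OC)c(OC)cc(OC)c1OC | intermediate
4 | 3-(bromomethyl)-1,2,4,5-tetramethoxybenzene | BrCc1c(OC)c(OC)cc(OC)c1OC | intermediate
5 | 2-methylcyclohex-2-en-1-one | CC1=CCCCC1=O | starting material
6 | bromomagnesium (3S)-2,3-dimethylcyclohex-1-en-1-olate | C[C@H]1CCCC(O[Mg]Br)=C1C | intermediate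
7 | trimethyl{[(3S)-2,3-dimethylcyclohex-1-en-1-yl]oxy}silane | C[C@H]1CCCC(O[Si](C)(C)C)=C1C | intermediate
8 | lithium (3S)-2,3-dimethylcyclohex-1-en-1-olate | C[C@H]1CCCC(O[Li])=C1C | intermediate
9 | (2R,3S)-2-(ArCH2)-2,3-dimethylcyclohexan-1-one | O=C1CCC[C@H](C)[C@@]1(C)Cc2c(OC)c(OC)cc(OC)c2OC | intermediate
10 | lithium (5S,6R)-6-(ArCH2)-5,6-dimethylcyclohex-1-en-1-olate | [Li]OC1=CCC[C@H](C)[C@@]1(C)Cc2c(OC)c(OC)cc(OC)c2OC | intermediate
11 | (2R,3S)-2-(ArCH2)-2,3,6-trimethylcyclohexan-1-one (both C6 epimers) | O=C1C(C)CC[C@H](C)[C@@]1(C)Cc2c(OC)c(OC)cc(OC)c2OC | intermediate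
12 | trimethyl{[(5S,6R)-6-(ArCH2)-2,5,6-trimethylcyclohex-1-en-1-yl]oxy}silane | C[Si](C)(C)OC1=C(C)CC[C@H](C)[C@@]1(C)Cc2c(OC)c(OC)cc(OC)c2OC | intermediate
13 | (5S,6R)-6-(ArCH2)-2,5,6-trimethylcyclohex-2-en-1-one | O=C1C(C)=CC[C@H](C)[C@@]1(C)Cc2c(OC)c(OC)cc(OC)c2OC | intermediate
14 | (5-chloropent-1-yn-1-yl)trimethylsilane | C[Si](C)(C)C#CCCCCl | starting material
15 | [5-(trimethylsilyl)pent-4-yn-1-yl]magnesium chloride | C[Si](C)(C)C#CCCC[Mg]Cl | intermediate
16 | (5S,6R)-6-(ArCH2)-2,5,6-trimethyl-1-[5-(trimethylsilyl)pent-4-yn-1-yl]cyclohex-2-en-1-ol (both C1 epimers) | OC1(CCCC#C[Si](C)(C)C)C(C)=CC[C@H](C)[C@@]1(C)Cc2c(OC)c(OC)cc(OC)c2OC | intermediate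
17 | (4R,5S)-4-(ArCH2)-2,4,5-trimethyl-3-[5-(trimethylsilyl)pent-4-yn-1-yl]cyclohex-2-en-1-one | O=C1C[C@H](C)[C@@](C)(Cc2c(OC)c(OC)cc(OC)c2OC)C(CCCC#C[Si](C)(C)C)=C1C | intermediate
18 | lithium (3S,4R,5S)-4-(ArCH2)-2,4,5-trimethyl-3-[5-(trimethylsilyl)pent-4-yn-1-yl]cyclohex-1-en-1-olate | [Li]OC1=C(C)[C@@H](CCCC#C[Si](C)(C)C)[C@](C)(Cc2c(OC)c(OC)cc(OC)c2OC)[C@@H](C)C1 | intermediate
19 | {[(3S,4R,5S)-4-(ArCH2)-2,4,5-trimethyl-3-[5-(trimethylsilyl)pent-4-yn-1-yl]cyclohex-1-en-1-yl]oxy}tri(propan-2-yl)silane | CC(C)[Si](OC1=C(C)[C@@H](CCCC#C[Si](C)(C)C)[C@](C)(Cc2c(OC)c(OC)cc(OC)c2OC)[C@@H](C)C1)(C(C)C)C(C)C | intermediate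
20 | {[(3S,4R,5S)-4-(ArCH2)-2,4,5-trimethyl-3-(pent-4-yn-1-yl)cyclohex-1-en-1-yl]oxy}tri(propan-2-yl)silane | CC(C)[Si](OC1=C(C)[C@@H](CCCC#C)[C@](C)(Cc2c(OC)c(OC)cc(OC)c2OC)[C@@H](C)C1)(C(C)C)C(C)C | intermediate
21 | (3S,4R,4aS,8aR)-4-(ArCH2)-3,4,8a-trimethyl-8-methylideneoctahydronaphthalen-1(2H)-one | C=C1CCC[C@H]2[C@](C)(Cc3c(OC)c(OC)cc(OC)c3OC)[C@@H](C)CC(=O)[C@@]12C | intermediate
22 | hydrazone of 21 at the ring carbonyl | C=C1CCC[C@H]2[C@](C)(Cc3c(OC)c(OC)cc(OC)c3OC)[C@@H](C)CC(=NN)[C@@]12C | intermediate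
23 | 1,2,4,5-tetramethoxy-3-{[(1R,2S,4aR,8aS)-1,2,4a-trimethyl-5-methylidenedecahydronaphthalen-1-yl]methyl}benzene | C=C1CCC[C@H]2[C@](C)(Cc3c(OC)c(OC)cc(OC)c3OC)[C@@H](C)CC[C@@]12C | intermediate
24 | 2,5-dimethoxy-3-{[(1R,2S,4aR,8aS)-1,2,4a-trimethyl-5-methylidenedecahydronaphthalen-1-yl]methyl}cyclohexa-2,5-diene-1,4-dione | C=C1CCC[C@H]2[C@](C)(CC3=C(OC)C(=O)C=C(OC)C3=O)[C@@H](C)CC[C@@]12C | intermediate
25 | potassium salt of 26 (hydroxyquinone oxygen deprotonated) | C=C1CCC[C@H]2[C@](C)(CC3=C([O-])C(=O)C=C(OC)C3=O)[C@@H](C)CC[C@@]12C.[K+] | intermediate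
26 | 2-hydroxy-5-methoxy-3-{[(1R,2S,4aR,8aS)-1,2,4a-trimethyl-5-methylidenedecahydronaphthalen-1-yl]methyl}cyclohexa-2,5-diene-1,4-dione (CID21727418) | C=C1CCC[C@H]2[C@](C)(CC3=C(O)C(=O)C=C(OC)C3=O)[C@@H](C)CC[C@@]12C | target

**Count and risks**

Total step count: 14. Longest linear sequence: 13 steps (from 1 through steps 1, 2 and 4 to 14).

Step 11. Protodesilylation of the enol ether by the protic co-solvent may outrun the slow 6-exo closure onto an unactivated alkyne that builds a quaternary carbon, or attack may occur on the α face of a twisted ring B and give the trans ring fusion. The fallback replaces π-acid activation by enolate cross-coupling. It sets out from 20: Bu4NF/AcOH in THF cleaves the enol ether to the ketone F7. Markovnikov bromoboration and protonolysis of the alkyne (B-bromo-9-borabicyclo[3.3.1]nonane, CH2Cl2, 0 °C, then AcOH) gives the 2-bromoalkene F8. Palladium-catalysed intramolecular α-alkenylation of the ketone (Pd(OAc)2, a bulky trialkylphosphine, NaOt-Bu, toluene, 70 °C) then closes ring A. The enolates equilibrate but only the C5 enolate can reach the alkenylpalladium unit, and reductive elimination from the cis-fused palladacycle should return the route at 21.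

Step 9. The silylalkyne or the arene may be over-reduced, proton exchange may scramble the enolate before trapping, or facial control in the protonation at C10 may be lost. The fallback sets C10 by a stereospecific sigmatropic hydrogen transfer instead of a protonation and avoids the dissolving metal. It sets out from 17: Luche reduction (NaBH4, CeCl3·7H2O, MeOH, –20 °C) should give by axial hydride attack the allylic alcohol F1 with the hydroxyl cis to the C8 methyl. Mitsunobu displacement with 2-nitrobenzenesulfonylhydrazide (PPh3, diethyl azodicarboxylate, THF, –30 °C) inverts C6 and gives the N-alkyl sulfonylhydrazide F2. On warming this loses the sulfinic acid to the allylic diazene F3, which transfers hydrogen suprafacially to the α face of C10 with loss of nitrogen and gives the transposed alkene F4 (C5=C6). Epoxidation (buffered m-chloroperbenzoic acid) gives the epoxide F5, and Meinwald rearrangement with hydride shift from C6 to C5 (LiClO4, toluene, heat) gives the ketone F6. Silylation under equilibrating conditions (i-Pr3SiOTf, Et3N, CH2Cl2, rt), which favours the more substituted C5=C6 enol ether, returns the route at 19.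

Step 12. Hydrazone formation at the neopentyl C6 carbonyl may be incomplete, or the exocyclic double bond may migrate under strong base at 200 °C. The fallback is a radical deoxygenation under neutral conditions. It sets out from 21: LiAlH4 in THF gives the alcohol F9, NaH/CS2/MeI gives the xanthate F10, and Barton–McCombie reduction (Bu3SnH, azobisisobutyronitrile, toluene, reflux, high stannane concentration so that hydrogen transfer outruns homoallyl radical rearrangement) returns the route at 23.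

Further compounds
F1 | step 9 | (1R,4R,5S)-4-(ArCH2)-2,4,5-trimethyl-3-[5-(trimethylsilyl)pent-4-yn-1-yl]cyclohex-2-en-1-ol | O[C@@H]1C[C@H](C)[C@@](C)(Cc2c(OC)c(OC)cc(OC)c2OC)C(CCCC#C[Si](C)(C)C)=C1C
F2 | step 9 | N-[(1S,4R,5S)-4-(ArCH2)-2,4,5-trimethyl-3-[5-(trimethylsilyl)pent-4-yn-1-yl]cyclohex-2-en-1-yl]-2-nitrobenzenesulfonohydrazide | NN([C@H]1C[C@H](C)[C@@](C)(Cc2c(OC)c(OC)cc(OC)c2OC)C(CCCC#C[Si](C)(C)C)=C1C)S(=O)(=O)c3ccccc3[N+](=O)[O-]
F3 | step 9 | [(1S,4R,5S)-4-(ArCH2)-2,4,5-trimethyl-3-[5-(trimethylsilyl)pent-4-yn-1-yl]cyclohex-2-en-1-yl]diazene | N=N[C@H]1C[C@H](C)[C@@](C)(Cc2c(OC)c(OC)cc(OC)c2OC)C(CCCC#C[Si](C)(C)C)=C1C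
F4 | step 9 | trimethyl(5-{(1R,5S,6R)-6-(ArCH2)-2,5,6-trimethylcyclohex-2-en-1-yl}pent-1-yn-1-yl)silane | CC1=CC[C@H](C)[C@@](C)(Cc2c(OC)c(OC)cc(OC)c2OC)[C@@H]1CCCC#C[Si](C)(C)C
F5 | step 9 | 2,3-epoxide of F4 (either face) | CC12OC1C[C@H](C)[C@@](C)(Cc3c(OC)c(OC)cc(OC)c3OC)[C@@H]2CCCC#C[Si](C)(C)C
F6 | step 9 | (3R,4R,5S)-4-(ArCH2)-2,4,5-trimethyl-3-[5-(trimethylsilyl)pent-4-yn-1-yl]cyclohexan-1-one (both C2 epimers) | CC1C(=O)C[C@H](C)[C@@](C)(Cc2c(OC)c(OC)cc(OC)c2OC)[C@@H]1CCCC#C[Si](C)(C)C
F7 | step 11 | (3R,4R,5S)-4-(ArCH2)-2,4,5-trimethyl-3-(pent-4-yn-1-yl)cyclohexan-1-one (both C2 epimers) | CC1C(=O)C[C@H](C)[C@@](C)(Cc2c(OC)c(OC)cc(OC)c2OC)[C@@H]1CCCC#C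
F8 | step 11 | (3R,4R,5S)-3-(4-bromopent-4-en-1-yl)-4-(ArCH2)-2,4,5-trimethylcyclohexan-1-one (both C2 epimers) | CC1C(=O)C[C@H](C)[C@@](C)(Cc2c(OC)c(OC)cc(OC)c2OC)[C@@H]1CCCC(Br)=C
F9 | step 12 | (3S,4R,4aS,8aR)-4-(ArCH2)-3,4,8a-trimethyl-8-methylidenedecahydronaphthalen-1-ol (both C1 epimers) | C=C1CCC[C@H]2[C@](C)(Cc3c(OC)c(OC)cc(OC)c3OC)[C@@H](C)CC(O)[C@@]12C
F10 | step 12 | O-[(3S,4R,4aS,8aR)-4-(ArCH2)-3,4,8a-trimethyl-8-methylidenedecahydronaphthalen-1-yl] S-methyl carbonodithioate | C=C1CCC[C@H]2[C@](C)(Cc3c(OC)c(OC)cc(OC)c3OC)[C@@H](C)CC(OC(=S)SC)[C@@]12C
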